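**Strategy.** The target is cut at the C9–C10 bond of ring B (labdane numbering), the bond between its two adjacent fully substituted carbons. Because C10 closes an allylic array that runs through C5 to the oxygen-bearing C6, that oxygen can anchor a ring-contracting Ireland–Claisen rearrangement. In one operation the silyl ketene acetal of a δ-lactone forms C9–C10, closes ring B, sets C9 and C10 by chirality transfer from C6, and leaves a C5–C6 alkene for the return of the oxygen. The precursor is the all-trans 3-(2-benzyloxyethyl)-4-methyl-6-(2,6,6-trimethylcyclohexenyl) δ-lactone, made from β-cyclocitral by allylboration, ring-closing metathesis, cuprate addition and alkylation.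

Key step: step 6

Remark: decalin atoms carry labdane numbers (ring A C1–C5/C10, ring B C5–C10, arm C11–C12, butenolide C13–C16); α is the face opposite the C10 methyl group; reagent 2 is taken as the commercial pentane solution.

Step 1
Reactants: 1 β-cyclocitral; 2 (−)-B-allyldiisopinocampheylborane
Product: 4 (S)-1-(2,6,6-trimethylcyclohex-1-en-1-yl)but-3-en-1-ol, via diisopinocampheylborinate ester 3 (not isolated)
Conditions: Et2O/pentane, −78 °C → rt; then NaOH, H2O2, 0 °C → rt
Reagents that add atoms: (−)-B-allyldiisopinocampheylborane (2), C=CCB([C@@H]1C[C@@H]2C[C@@H](C2(C)C)[C@H]1C)[C@@H]1C[C@@H]2C[C@@H](C2(C)C)[C@H]1C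
Why: Brown allylboration through a six-membered chair transition state, in which the isopinocampheyl groups derived from (+)-α-pinene direct allyl transfer to the Si face of the hindered aldehyde and should set the (S)-carbinol that becomes C6.

Step 2
Reactants: 4 (S)-1-(2,6,6-trimethylcyclohex-1-en-1-yl)but-3-en-1-ol; 5 acryloyl chloride
Product: 6 (S)-1-(2,6,6-trimethylcyclohex-1-en-1-yl)but-3-en-1-yl acrylate
Conditions: Et3N, DMAP (cat.), CH2Cl2, −20 → 0 °C
Reagents that add atoms: acryloyl chloride (5), C=CC(Cl)=O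
Why: DMAP-catalysed acylation of a secondary alcohol with an acid chloride, which does not touch the stereocenter.

Step 3
Reactants: 6 (S)-1-(2,6,6-trimethylcyclohex-1-en-1-yl)but-3-en-1-yl acrylate
Product: 7 (S)-6-(2,6,6-trimethylcyclohex-1-en-1-yl)-5,6-dihydro-2H-pyran-2-one
Conditions: second-generation Grubbs catalyst RuCl2(=CHPh)(PCy3)(H2IMes) (5 mol%), CH2Cl2 (dilute), 40 °C
Reagents that add atoms: none
Why: Ring-closing metathesis of the terminal alkene with the acrylate closes the unsaturated six-membered lactone with loss of ethylene, while the tetrasubstituted ring alkene is inert to the ruthenium carbene.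

Step 4
Reactants: 7 (S)-6-(2,6,6-trimethylcyclohex-1-en-1-yl)-5,6-dihydro-2H-pyran-2-one
Product: 9 (4R,6S)-4-methyl-6-(2,6,6-trimethylcyclohex-1-en-1-yl)oxan-2-one, via trimethylsilyl ketene acetal 8 (not isolated)
Conditions: Me2CuLi (from MeLi, CuI), Me3SiCl, Et2O/THF, −78 → −40 °C; aq. NH4Cl, rt
Reagents that add atoms: lithium dimethylcuprate, [Li+].C[Cu-]C
Why: Chlorosilane-accelerated Gilman cuprate 1,4-addition to the unsaturated δ-lactone, in which methyl enters axially on the half-chair face anti to the C6 substituent and should give the 4,6-trans lactone (the C8 methyl); the enolate is trapped in the flask as silyl ketene acetal 8, which the aqueous work-up hydrolyses to the lactone, and conjugate addition is expected to outrun SN2′ attack on the tetrasubstituted allylic ester.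

Step 5
Reactants: 9 (4R,6S)-4-methyl-6-(2,6,6-trimethylcyclohex-1-en-1-yl)oxan-2-one; 10 benzyl 2-iodoethyl ether
Product: 12 (3S,4R,6S)-3-[2-(benzyloxy)ethyl]-4-methyl-6-(2,6,6-trimethylcyclohex-1-en-1-yl)oxan-2-one, via lithium enolate 11 (not isolated)
Conditions: LDA, THF, −78 °C; 10, DMPU, −78 → −20 °C
Reagents that add atoms: benzyl 2-iodoethyl ether (10), ICCOCc1ccccc1
Why: Alkylation of the lactone lithium enolate, generated from the isolated lactone with LDA, with a primary iodide anti to the C4 methyl; a copper-free lithium enolate in THF/DMPU is needed for this sluggish β-alkoxy iodide, and the new C3 center is of no consequence since it becomes trigonal in step 6.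

Step 6
Reactants: 12 (3S,4R,6S)-3-[2-(benzyloxy)ethyl]-4-methyl-6-(2,6,6-trimethylcyclohex-1-en-1-yl)oxan-2-one
Product: 16 (1R,2R,8aS)-1-[2-(benzyloxy)ethyl]-2,5,5,8a-tetramethyl-1,2,3,5,6,7,8,8a-octahydronaphthalene-1-carboxylic acid, via lithium enolate 13 (not isolated), via silyl ketene acetal 14 (not isolated), via silyl ester 15 (not isolated)
Conditions: LDA, THF, −78 °C; TBSCl, DMPU, −78 → 0 °C; toluene, 110 °C; then AcOH, THF/H2O, 40 °C
Reagents that add atoms: none
Why: Enolisation at C3 and O-silylation give the cyclic silyl ketene acetal 14, whose [3,3]-sigmatropic (Ireland–Claisen) shift joins the ketene acetal carbon (C9) to the methyl-bearing alkene carbon (C10) as the allylic C6–O bond breaks, a concerted intramolecular path suited to joining two fully substituted carbons. The closest known reaction type is the ring contraction of 6-alkenyl δ-lactone silyl ketene acetals to cyclohexenecarboxylic acids. Ring B is closed as a cyclohexene by contraction of the six-membered lactone through a boat transition state, a bicyclo[2.2.2]-like array with C9 and C6 at the bridgeheads, because the lactone tether rules out the chair. C10 is set by suprafacial 1,3-chirality transfer from the (S)-carbinol carbon C6, and C9 by the ring-fixed ketene acetal geometry within the same array, which should leave the carboxyl on the α face and the benzyloxyethyl arm on the β face, cis to the C10 methyl. The step needs complete facial fidelity, which the tether enforces, and a passable inside position for the C10 methyl, which the 4,6-trans lactone secures by turning only the C8 hydrogen toward it. Mild acid then hydrolyses silyl ester 15 to acid 16 without touching the benzyl ether or the alkene.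

Step 7
Reactants: 16 (1R,2R,8aS)-1-[2-(benzyloxy)ethyl]-2,5,5,8a-tetramethyl-1,2,3,5,6,7,8,8a-octahydronaphthalene-1-carboxylic acid
Product: 19 (1R,2R,4S,4aS,8aS)-1-[2-(benzyloxy)ethyl]-4-hydroxy-2,5,5,8a-tetramethyldecahydronaphthalene-1-carboxylic acid, via trimethylsilyl ester 17 (not isolated), via alkylborane 18 (not isolated)
Conditions: (Me3Si)2NH, THF, 50 °C, evaporate; BH3·THF, 0 → 40 °C; NaOH, H2O2, 0 °C → rt; 1 M HCl
Reagents that add atoms: hydrogen peroxide, OO
Why: Because borane reduces free carboxylic acids, the acid is masked in the flask as its trimethylsilyl ester before hydroboration–oxidation; syn addition of B–H to the trisubstituted C5–C6 alkene from the α face, away from the axial β-methyl groups on C10 and C4, should put boron on C6 and hydrogen on C5 (5α-H, 6α-OH, trans-decalin), and the alkaline peroxide work-up also cleaves the silyl ester.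

Step 8
Reactants: 19 (1R,2R,4S,4aS,8aS)-1-[2-(benzyloxy)ethyl]-4-hydroxy-2,5,5,8a-tetramethyldecahydronaphthalene-1-carboxylic acid
Product: 21 1-{(1R,2R,4S,4aS,8aS)-1-[2-(benzyloxy)ethyl]-4-hydroxy-2,5,5,8a-tetramethyldecahydronaphthalen-1-yl}ethan-1-one, via trilithium gem-diolate 20 (not isolated)
Conditions: MeLi (5 equiv), THF/Et2O, 0 °C → rt; inverse quench into cold 1 M HCl
Reagents that add atoms: methyllithium, [Li]C
Why: Addition of methyllithium to the lithium carboxylate gives a gem-diolate that is stable until work-up and then collapses to the methyl ketone (the classical conversion of a hindered acid into its methyl ketone), the C6 alkoxide being a spectator and no stereocenter being affected.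

Step 9
Reactants: 21 1-{(1R,2R,4S,4aS,8aS)-1-[2-(benzyloxy)ethyl]-4-hydroxy-2,5,5,8a-tetramethyldecahydronaphthalen-1-yl}ethan-1-one
Product: 22 (1R,2R,4S,4aS,8aS)-1-[2-(benzyloxy)ethyl]-4-hydroxy-2,5,5,8a-tetramethyldecahydronaphthalen-1-yl acetate
Conditions: mCPBA, NaHCO3, CH2Cl2, 0 °C → rt
Reagents that add atoms: mCPBA, OOC(=O)c1cccc(Cl)c1
Why: Baeyer–Villiger oxidation, in which the fully substituted C9 migrates in the Criegee intermediate in preference to methyl and with retention, so that oxygen takes the α position on C9 as its acetate while the secondary alcohol and the benzyl ether are inert to the peracid.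

Step 10
Reactants: 22 (1R,2R,4S,4aS,8aS)-1-[2-(benzyloxy)ethyl]-4-hydroxy-2,5,5,8a-tetramethyldecahydronaphthalen-1-yl acetate
Product: 23 (1R,2R,4S,4aS,8aS)-1-[2-(benzyloxy)ethyl]-2,5,5,8a-tetramethyldecahydronaphthalene-1,4-diol
Conditions: LiAlH4, THF, 0 °C → rt
Reagents that add atoms: none
Why: Hydride reduction removes the hindered tertiary acetate, which mild base would cleave only slowly, so that the single acetate of the target can later be placed on C6.

Step 11
Reactants: 23 (1R,2R,4S,4aS,8aS)-1-[2-(benzyloxy)ethyl]-2,5,5,8a-tetramethyldecahydronaphthalene-1,4-diol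
Product: 24 (1R,2R,4S,4aS,8aS)-1-(2-hydroxyethyl)-2,5,5,8a-tetramethyldecahydronaphthalene-1,4-diol
Conditions: H2 (1 atm), Pd/C, EtOH, rt
Reagents that add atoms: none
Why: Hydrogenolysis of the benzyl ether over palladium on carbon, at a stage where no alkene or other reducible group is present.

Step 12
Reactants: 24 (1R,2R,4S,4aS,8aS)-1-(2-hydroxyethyl)-2,5,5,8a-tetramethyldecahydronaphthalene-1,4-diol
Product: 25 2-[(1R,2R,4S,4aS,8aS)-1,4-dihydroxy-2,5,5,8a-tetramethyldecahydronaphthalen-1-yl]acetaldehyde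
Conditions: TEMPO (cat.), PhI(OAc)2, CH2Cl2, rt
Reagents that add atoms: none
Why: The oxoammonium oxidation distinguishes the unhindered primary alcohol from the hindered secondary C6 and the tertiary C9 hydroxyls and stops at the aldehyde.

Step 13
Reactants: 25 2-[(1R,2R,4S,4aS,8aS)-1,4-dihydroxy-2,5,5,8a-tetramethyldecahydronaphthalen-1-yl]acetaldehyde; 26 3-(triphenyl-λ5-phosphanylidene)oxolan-2-one
Product: 27 (E)-3-{2-[(1R,2R,4S,4aS,8aS)-1,4-dihydroxy-2,5,5,8a-tetramethyldecahydronaphthalen-1-yl]ethylidene}oxolan-2-one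
Conditions: CH2Cl2, rt → 40 °C
Reagents that add atoms: 3-(triphenyl-λ5-phosphanylidene)oxolan-2-one (26), O=C1OCCC1=P(c1ccccc1)(c1ccccc1)c1ccccc1
Why: Wittig olefination with the stabilised lactone ylide under neutral conditions, which spares the β-hydroxy aldehyde from retro-aldol cleavage and should give the (E)-alkylidene lactone.

Step 14
Reactants: 27 (E)-3-{2-[(1R,2R,4S,4aS,8aS)-1,4-dihydroxy-2,5,5,8a-tetramethyldecahydronaphthalen-1-yl]ethylidene}oxolan-2-one
Product: 28 3-{2-[(1R,2R,4S,4aS,8aS)-1,4-dihydroxy-2,5,5,8a-tetramethyldecahydronaphthalen-1-yl]ethyl}furan-2(5H)-one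
Conditions: RhCl3·3H2O (cat.), EtOH, 75 °C
Reagents that add atoms: none
Why: Rhodium hydride-mediated alkene migration (hydrometalation then β-hydride elimination) moves the exocyclic double bond into the ring to the more stable endocyclic butenolide, as known for α-alkylidene lactones and 2-alkylidenecyclopentanones.

Step 15
Reactants: 28 3-{2-[(1R,2R,4S,4aS,8aS)-1,4-dihydroxy-2,5,5,8a-tetramethyldecahydronaphthalen-1-yl]ethyl}furan-2(5H)-one
Product: 29 3-{2-[(1R,2R,4S,4aS,8aS)-4-acetoxy-1-hydroxy-2,5,5,8a-tetramethyldecahydronaphthalen-1-yl]ethyl}furan-2(5H)-one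
Conditions: Ac2O, pyridine, DMAP (cat.), CH2Cl2, 0 °C → rt
Reagents that add atoms: acetic anhydride, CC(=O)OC(C)=O
Why: Acetylation under these conditions is selective for the secondary 6α-hydroxyl, since the tertiary C9 hydroxyl flanked by the quaternary C10 does not react.

**Compound list**

1 | β-cyclocitral (2,6,6-trimethylcyclohex-1-ene-1-carbaldehyde) | CC1=C(C=O)C(C)(C)CCC1 | starting material
2 | (−)-B-allyldiisopinocampheylborane, the reagent derived from (+)-α-pinene | C=CCB([C@@H]1C[C@@H]2C[C@@H](C2(C)C)[C@H]1C)[C@@H]1C[C@@H]2C[C@@H](C2(C)C)[C@H]1C | starting material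
3 | diisopinocampheylborinate ester of 4 (not isolated) | C=CC[C@H](OB([C@@H]1C[C@@H]2C[C@@H](C2(C)C)[C@H]1C)[C@@H]1C[C@@H]2C[C@@H](C2(C)C)[C@H]1C)C1=C(C)CCCC1(C)C | intermediate
4 | (S)-1-(2,6,6-trimethylcyclohex-1-en-1-yl)but-3-en-1-ol | C=CC[C@H](O)C1=C(C)CCCC1(C)C | intermediate
5 | acryloyl chloride | C=CC(Cl)=O | starting material
6 | (S)-1-(2,6,6-trimethylcyclohex-1-en-1-yl)but-3-en-1-yl acrylate | C=CC[C@H](OC(=O)C=C)C1=C(C)CCCC1(C)C | intermediate
7 | (S)-6-(2,6,6-trimethylcyclohex-1-en-1-yl)-5,6-dihydro-2H-pyran-2-one | O=C1O[C@H](C2=C(C)CCCC2(C)C)CC=C1 | intermediate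
8 | trimethylsilyl ketene acetal of 9, (4R,6S) (not isolated) | C[Si](C)(C)OC1=C[C@H](C)C[C@H](O1)C1=C(C)CCCC1(C)C | intermediate
9 | (4R,6S)-4-methyl-6-(2,6,6-trimethylcyclohex-1-en-1-yl)oxan-2-one, 4,6-trans | O=C1O[C@H](C2=C(C)CCCC2(C)C)C[C@@H](C)C1 | intermediate
10 | benzyl 2-iodoethyl ether | ICCOCc1ccccc1 | starting material
11 | lithium enolate of 9, (4R,6S) (not isolated) | [Li]OC1=C[C@H](C)C[C@H](O1)C1=C(C)CCCC1(C)C | intermediate
12 | (3S,4R,6S)-3-[2-(benzyloxy)ethyl]-4-methyl-6-(2,6,6-trimethylcyclohex-1-en-1-yl)oxan-2-one, 3,4-trans and 4,6-trans (key-step precursor) | O=C1O[C@H](C2=C(C)CCCC2(C)C)C[C@@H](C)[C@@H]1CCOCc1ccccc1 | intermediate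
13 | lithium enolate of 12, (4R,6S) (not isolated) | [Li]OC1=C(CCOCc2ccccc2)[C@H](C)C[C@H](O1)C1=C(C)CCCC1(C)C | intermediate
14 | tert-butyldimethylsilyl ketene acetal of 12, (4R,6S) (not isolated) | CC(C)(C)[Si](C)(C)OC1=C(CCOCc2ccccc2)[C@H](C)C[C@H](O1)C1=C(C)CCCC1(C)C | intermediate
15 | tert-butyldimethylsilyl ester of 16 (not isolated) | C1C=C2C(C)(C)CCC[C@]2(C)[C@@](C(=O)O[Si](C)(C)C(C)(C)C)(CCOCc3ccccc3)[C@@H]1C | intermediate
16 | (1R,2R,8aS)-1-[2-(benzyloxy)ethyl]-2,5,5,8a-tetramethyl-1,2,3,5,6,7,8,8a-octahydronaphthalene-1-carboxylic acid; C5=C6 alkene, 8α-methyl, 9α-carboxyl, 9β-arm, 10β-methyl (key-step product) | C1C=C2C(C)(C)CCC[C@]2(C)[C@@](C(=O)O)(CCOCc3ccccc3)[C@@H]1C | intermediate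
17 | trimethylsilyl ester of 16 (not isolated) | C1C=C2C(C)(C)CCC[C@]2(C)[C@@](C(=O)O[Si](C)(C)C)(CCOCc3ccccc3)[C@@H]1C | intermediate
18 | 6α-boryl-5α-H trimethylsilyl ester (alkylborane, not isolated) | B[C@H]1C[C@@H](C)[C@](C(=O)O[Si](C)(C)C)(CCOCc2ccccc2)[C@@]2(C)CCCC(C)(C)[C@H]12 | intermediate
19 | (1R,2R,4S,4aS,8aS)-1-[2-(benzyloxy)ethyl]-4-hydroxy-2,5,5,8a-tetramethyldecahydronaphthalene-1-carboxylic acid; 5α-H, 6α-OH, 9α-carboxyl | O[C@H]1C[C@@H](C)[C@](C(=O)O)(CCOCc2ccccc2)[C@@]2(C)CCCC(C)(C)[C@H]12 | intermediate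
20 | trilithium salt of the methyllithium adduct of 19 (C6 alkoxide and C9 gem-diolate, not isolated) | [Li]O[C@H]1C[C@@H](C)[C@](C(C)(O[Li])O[Li])(CCOCc2ccccc2)[C@@]2(C)CCCC(C)(C)[C@H]12 | intermediate
21 | 1-{(1R,2R,4S,4aS,8aS)-1-[2-(benzyloxy)ethyl]-4-hydroxy-2,5,5,8a-tetramethyldecahydronaphthalen-1-yl}ethan-1-one; 9α-acetyl | O[C@H]1C[C@@H](C)[C@](C(C)=O)(CCOCc2ccccc2)[C@@]2(C)CCCC(C)(C)[C@H]12 | intermediate
22 | (1R,2R,4S,4aS,8aS)-1-[2-(benzyloxy)ethyl]-4-hydroxy-2,5,5,8a-tetramethyldecahydronaphthalen-1-yl acetate; 9α-acetoxy, 6α-OH | O[C@H]1C[C@@H](C)[C@](OC(C)=O)(CCOCc2ccccc2)[C@@]2(C)CCCC(C)(C)[C@H]12 | intermediate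
23 | (1R,2R,4S,4aS,8aS)-1-[2-(benzyloxy)ethyl]-2,5,5,8a-tetramethyldecahydronaphthalene-1,4-diol; 6α,9α-diol | O[C@H]1C[C@@H](C)[C@](O)(CCOCc2ccccc2)[C@@]2(C)CCCC(C)(C)[C@H]12 | intermediate
24 | (1R,2R,4S,4aS,8aS)-1-(2-hydroxyethyl)-2,5,5,8a-tetramethyldecahydronaphthalene-1,4-diol | O[C@H]1C[C@@H](C)[C@](O)(CCO)[C@@]2(C)CCCC(C)(C)[C@H]12 | intermediate
25 | 2-[(1R,2R,4S,4aS,8aS)-1,4-dihydroxy-2,5,5,8a-tetramethyldecahydronaphthalen-1-yl]acetaldehyde | O[C@H]1C[C@@H](C)[C@](O)(CC=O)[C@@]2(C)CCCC(C)(C)[C@H]12 | intermediate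
26 | 3-(triphenyl-λ5-phosphanylidene)oxolan-2-one | O=C1OCCC1=P(c1ccccc1)(c1ccccc1)c1ccccc1 | starting material
27 | (E)-3-{2-[(1R,2R,4S,4aS,8aS)-1,4-dihydroxy-2,5,5,8a-tetramethyldecahydronaphthalen-1-yl]ethylidene}oxolan-2-one | O[C@H]1C[C@@H](C)[C@](O)(C/C=C2\CCOC2=O)[C@@]2(C)CCCC(C)(C)[C@H]12 | intermediate
28 | 3-{2-[(1R,2R,4S,4aS,8aS)-1,4-dihydroxy-2,5,5,8a-tetramethyldecahydronaphthalen-1-yl]ethyl}furan-2(5H)-one | O[C@H]1C[C@@H](C)[C@](O)(CCC2=CCOC2=O)[C@@]2(C)CCCC(C)(C)[C@H]12 | intermediate
29 | CNP0205088.2, 3-{2-[(1R,2R,4S,4aS,8aS)-4-acetoxy-1-hydroxy-2,5,5,8a-tetramethyldecahydronaphthalen-1-yl]ethyl}furan-2(5H)-one (6α-acetoxy-9α-hydroxylabd-13-en-16,15-olide; 5S,6S,8R,9R,10S) | CC(=O)O[C@H]1C[C@@H](C)[C@](O)(CCC2=CCOC2=O)[C@@]2(C)CCCC(C)(C)[C@H]12 | target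

**Step count.** Total: 15 steps. Longest linear sequence: 15 steps (from β-cyclocitral).

**Steps most likely to fail**

1. Step 6. The boat transition state has to join two fully substituted carbons. The ketene acetal may instead ionise at the allylic C6–O bond or eliminate before it rearranges, and enolisation or O-silylation of the α-branched lactone may be incomplete. The fallback sets out from lactone 12 and makes the C9–C10 bond by radical cyclisation instead of a sigmatropic shift. The enolate of 12 (LDA, THF, −78 °C) is selenenylated with PhSeCl to the 3-(phenylselanyl) lactone F1 (either C3 epimer serves). Bu3SnH and AIBN (slow addition, toluene, 110 °C) generate the tertiary α-acyl radical. The lactone ring holds it over the cyclohexene, so it should add 6-endo to the methyl-bearing carbon on the same face as in the rearrangement. The resulting C5 radical takes hydrogen from the stannane to give the bridged lactone F2, in which the C6–O bond from the allylboration is kept. Opening of F2 with KOH in aqueous DMSO at 80 °C and acidification returns to the route at hydroxy acid 19, so step 7 is then not needed. The open points of this path are competing 5-exo closure and the face of hydrogen transfer to C5.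

2. Step 8. Methyllithium may fail to add to the carboxylate on C9, which is flanked by the quaternary C10 and the tertiary C8, or the ketone freed on quenching may take up a second equivalent. The fallback sets out from hydroxy acid 19 and places the C9 oxygen through a formate instead of an acetate. LiAlH4 (THF, 65 °C) reduces the carboxyl to the primary alcohol, diol F3. TEMPO with PhI(OAc)2 oxidises only the primary hydroxyl to hydroxy aldehyde F4. Baeyer–Villiger oxidation with mCPBA, in which the fully substituted C9 should migrate in preference to hydrogen, gives formate F5. K2CO3 in MeOH cleaves the formate and returns to the route at diol 23, so steps 9 and 10 are then not needed.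

3. Step 14. The alkene migration may stop at an unfavourable equilibrium, or the acidic rhodium chloride medium may dehydrate the tertiary C9 alcohol. The fallback sets out from triol 24 and builds the butenolide with its double bond already in the ring. I2, PPh3 and imidazole convert the primary hydroxyl into iodide F6, and TMSOTf with 2,6-lutidine caps the two remaining hydroxyls to give bis(trimethylsilyl) ether F7. 3-(Phenylsulfanyl)oxolan-2-one F8 (from 3-bromooxolan-2-one, thiophenol and Et3N) is deprotonated with LiHMDS in THF/DMPU and alkylated with F7 to sulfide F9. mCPBA at −78 °C gives sulfoxide F10, which on heating in toluene at 110 °C should undergo syn elimination toward the ring CH2 to the butenolide bis(silyl) ether F11. 1 M HCl in THF removes the silyl groups and returns to the route at diol butenolide 28.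

**Further compounds**

F1 | step 6 | (4R,6S)-3-[2-(benzyloxy)ethyl]-4-methyl-3-(phenylselanyl)-6-(2,6,6-trimethylcyclohex-1-en-1-yl)oxan-2-one, mixture at C3 | O=C1O[C@H](C2=C(C)CCCC2(C)C)C[C@@H](C)C1(CCOCc1ccccc1)[Se]c1ccccc1
F2 | step 6 | bridged lactone of 19 (C9α-carbonyl to C6α-oxygen, 2-oxabicyclo[2.2.2]octan-3-one fused to ring A, 5α-H) | O=C3O[C@H]1C[C@@H](C)[C@]3(CCOCc2ccccc2)[C@@]2(C)CCCC(C)(C)[C@H]12
F3 | step 8 | (1R,2R,4S,4aS,8aS)-1-[2-(benzyloxy)ethyl]-1-(hydroxymethyl)-2,5,5,8a-tetramethyldecahydronaphthalen-4-ol | O[C@H]1C[C@@H](C)[C@](CO)(CCOCc2ccccc2)[C@@]2(C)CCCC(C)(C)[C@H]12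
F4 | step 8 | (1R,2R,4S,4aS,8aS)-1-[2-(benzyloxy)ethyl]-4-hydroxy-2,5,5,8a-tetramethyldecahydronaphthalene-1-carbaldehyde | O[C@H]1C[C@@H](C)[C@](C=O)(CCOCc2ccccc2)[C@@]2(C)CCCC(C)(C)[C@H]12
F5 | step 8 | (1R,2R,4S,4aS,8aS)-1-[2-(benzyloxy)ethyl]-4-hydroxy-2,5,5,8a-tetramethyldecahydronaphthalen-1-yl formate | O[C@H]1C[C@@H](C)[C@](OC=O)(CCOCc2ccccc2)[C@@]2(C)CCCC(C)(C)[C@H]12
F6 | step 14 | (1R,2R,4S,4aS,8aS)-1-(2-iodoethyl)-2,5,5,8a-tetramethyldecahydronaphthalene-1,4-diol | O[C@H]1C[C@@H](C)[C@](O)(CCI)[C@@]2(C)CCCC(C)(C)[C@H]12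
F7 | step 14 | bis(trimethylsilyl) ether of F6 | C[Si](C)(C)O[C@H]1C[C@@H](C)[C@](O[Si](C)(C)C)(CCI)[C@@]2(C)CCCC(C)(C)[C@H]12
F8 | step 14 | 3-(phenylsulfanyl)oxolan-2-one | O=C1OCCC1Sc1ccccc1
F9 | step 14 | 3-(phenylsulfanyl)-3-[2-(decalinyl)ethyl]oxolan-2-one bis(trimethylsilyl) ether, mixture at the lactone α-carbon | C[Si](C)(C)O[C@H]1C[C@@H](C)[C@](O[Si](C)(C)C)(CCC2(Sc3ccccc3)CCOC2=O)[C@@]2(C)CCCC(C)(C)[C@H]12
F10 | step 14 | sulfoxide of F9 | C[Si](C)(C)O[C@H]1C[C@@H](C)[C@](O[Si](C)(C)C)(CCC2(S(=O)c3ccccc3)CCOC2=O)[C@@]2(C)CCCC(C)(C)[C@H]12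
F11 | step 14 | bis(trimethylsilyl) ether of 28 | C[Si](C)(C)O[C@H]1C[C@@H](C)[C@](O[Si](C)(C)C)(CCC2=CCOC2=O)[C@@]2(C)CCCC(C)(C)[C@H]12
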